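**Plan**

1. Retrosynthesis: the quinone ring is cut at C4–C5 and C6–C1, the two acyl–CH bonds flanking its unsubstituted C5H=C6H edge. This gives acetylene and a maleoylcobalt metallacycle, the CO–CO-opened form of a 3-(furan-2-yl)cyclobut-3-ene-1,2-dione. Further cuts follow in this order: furan C2–cyclobutene bond (Stille), ester C–O, prenyl C=C (cross-metathesis), carbinol C–CH2 bond (allylboration of 5-bromofuran-3-carbaldehyde).
2. Enabling feature: in the quinone ring, C1(=O)–C2(furyl)=C3H–C4(=O) is a maleoyl unit that maps onto a strained cyclobutenedione. The opposite edge C5H=C6H carries no substituent, so it is acetylene itself and no regiochemical question arises.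
3. Forward: the furan is bought with bromine at C5. The side chain is built, Br is exchanged for SnBu3, the ester is put on, the four-membered ring is attached, cobalt is inserted, and the six-membered quinone ring is closed last. The four-membered ring and the cobalt are helpers that disappear in the key step; no protecting group is used.
4. Stereochemistry: the single (S) centre comes from a reagent-controlled Brown allylboration with (−)-Ipc2B(allyl); no later step breaks a bond at that carbon.

Key step: step 10

Assumption: 5-bromofuran-3-carbaldehyde, diisopropyl squarate, (−)-Ipc2B(allyl) (pentane solution) and CoCl(PPh3)3 are taken as catalogue reagents.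

**Route**

Step 1
Reactants: 1 5-bromofuran-3-carbaldehyde; 2 (−)-B-allyldiisopinocampheylborane
Product: 3 (S)-1-(5-bromofuran-3-yl)but-3-en-1-ol
Conditions: 2 (1.2 equiv, pentane solution), Et2O, −100 to −78 °C; then NaOH aq, 30% H2O2, 0 °C to rt
Reagents that add atoms: none
Why: Brown asymmetric allylboration through a closed six-membered chair (Zimmerman–Traxler) transition state, in which the isopinocampheyl groups derived from (+)-α-pinene deliver the allyl group to the Si face of the aldehyde, which for an aryl or heteroaryl aldehyde gives the (S)-carbinol.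

Step 2
Reactants: 3 (S)-1-(5-bromofuran-3-yl)but-3-en-1-ol; 4 2-methylbut-2-ene
Product: 5 (S)-1-(5-bromofuran-3-yl)-4-methylpent-3-en-1-ol
Conditions: second-generation Grubbs catalyst RuCl2(=CHPh)(PCy3)(SIMes) (5 mol %), 4 (excess)/CH2Cl2, 40 °C
Reagents that add atoms: none
Why: Ruthenium-catalysed olefin cross-metathesis of the terminal alkene with an excess of the trisubstituted partner 4 transfers the isopropylidene unit and releases propene, the standard allyl-to-prenyl conversion, which tolerates the free alcohol and the bromofuran and does not touch the stereocentre.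

Step 3
Reactants: 5 (S)-1-(5-bromofuran-3-yl)-4-methylpent-3-en-1-ol
Product: 7 (S)-4-methyl-1-[5-(tributylstannyl)furan-3-yl]pent-3-en-1-ol, via dilithio alkoxide 6 (not isolated)
Conditions: n-BuLi (2.2 equiv), THF, −78 °C; Bu3SnCl (1.1 equiv), −78 to 0 °C; water quench
Reagents that add atoms: tributyltin chloride, CCCC[Sn](Cl)(CCCC)CCCC
Why: After deprotonation of the hydroxyl by the first equivalent of n-BuLi, bromine–lithium exchange at the furan α-carbon is much faster than any ring deprotonation, so the metal is placed exactly where the bromine was (C5, giving the 2,4-pattern) and the furyllithium is trapped by Bu3SnCl (lithiation–stannylation) without protection of the alcohol.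

Step 4
Reactants: 7 (S)-4-methyl-1-[5-(tributylstannyl)furan-3-yl]pent-3-en-1-ol; 8 3-methylbut-2-enoic acid
Product: 9 (S)-4-methyl-1-[5-(tributylstannyl)furan-3-yl]pent-3-en-1-yl 3-methylbut-2-enoate
Conditions: 8 (1.5 equiv), DCC (1.5 equiv), DMAP (0.2 equiv), CH2Cl2, 0 °C to rt (acid, DCC and DMAP premixed before 7 is added)
Reagents that add atoms: none
Why: Steglich esterification acylates the secondary alcohol through the acylpyridinium ion without breaking the C–O bond of the stereocentre (retention), under conditions too mild to move the double bond of the acid out of conjugation or to cleave the furyl–tin bond.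

Step 5
Reactants: 10 diisopropyl squarate (3,4-diisopropoxycyclobut-3-ene-1,2-dione)
Product: 12 3-isopropoxycyclobut-3-ene-1,2-dione, via hydride adduct 11 (not isolated)
Conditions: LiAlH(OtBu)3 (1.05 equiv), THF, −78 °C; then 6 M HCl, CH2Cl2, 0 °C to rt
Reagents that add atoms: water, O
Why: Selective 1,2-addition of one hydride to a squarate carbonyl gives carbinol 11, which acid ionises with allylic transposition (loss of the hydroxyl, hydrolysis of the enol ether carbon at the other end of the allyl cation) to the semisquarate, the established reduction–hydrolysis route to 3-alkoxycyclobutenediones.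

Step 6
Reactants: 12 3-isopropoxycyclobut-3-ene-1,2-dione
Product: 13 3-hydroxycyclobut-3-ene-1,2-dione (semisquaric acid)
Conditions: 6 M HCl aq, THF, 50 °C; evaporation to dryness
Reagents that add atoms: water, O
Why: Acid hydrolysis of the vinylogous ester by addition of water to C3 and loss of propan-2-ol gives the strongly acidic vinylogous carboxylic acid, isolated by evaporation.

Step 7
Reactants: 13 3-hydroxycyclobut-3-ene-1,2-dione
Product: 14 3-chlorocyclobut-3-ene-1,2-dione
Conditions: (COCl)2 (1.5 equiv), DMF (cat.), CH2Cl2, 0 °C to rt; volatiles removed (toluene chase), used at once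
Reagents that add atoms: oxalyl chloride, O=C(Cl)C(=O)Cl
Why: Oxalyl chloride with catalytic DMF (Vilsmeier-type activation) converts the vinylogous acid into the vinylogous acid chloride by addition–elimination at C3, as in the preparation of squaric dichloride and other chlorocyclobutenediones.

Step 8
Reactants: 9 (S)-4-methyl-1-[5-(tributylstannyl)furan-3-yl]pent-3-en-1-yl 3-methylbut-2-enoate; 14 3-chlorocyclobut-3-ene-1,2-dione
Product: 15 (S)-1-[5-(3,4-dioxocyclobut-1-en-1-yl)furan-3-yl]-4-methylpent-3-en-1-yl 3-methylbut-2-enoate
Conditions: 14 (1.2 equiv), PdCl(CH2Ph)(PPh3)2 (5 mol %), CuI (10 mol %), MeCN, rt to 50 °C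
Reagents that add atoms: none
Why: Stille coupling of a chlorocyclobutenedione with an organostannane: the vinylogous acyl chloride C–Cl bond adds to zerovalent palladium far faster than any other bond in either partner, the α-furylstannane transmetalates readily with CuI assistance, and the neutral conditions spare the ester, the prenyl group and the stereocentre.

Step 9
Reactants: 15 (S)-1-[5-(3,4-dioxocyclobut-1-en-1-yl)furan-3-yl]-4-methylpent-3-en-1-yl 3-methylbut-2-enoate
Product: 17 chloro(dimethylglyoxime)(pyridine)maleoylcobalt complex of 15 (3-aryl-1-cobaltacyclopent-3-ene-2,5-dione; trivalent cobalt), via bis(triphenylphosphine) maleoylcobalt chloride 16 (not isolated)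
Conditions: CoCl(PPh3)3 (1.1 equiv), benzene, rt, N2; then dimethylglyoxime (1.2 equiv), pyridine, rt; chromatography
Reagents that add atoms: chlorotris(triphenylphosphine)cobalt CoCl(PPh3)3, Cl[Co-3]([P+](c1ccccc1)(c1ccccc1)c1ccccc1)([P+](c1ccccc1)(c1ccccc1)c1ccccc1)[P+](c1ccccc1)(c1ccccc1)c1ccccc1; dimethylglyoxime, CC(=NO)C(C)=NO; pyridine, c1ccncc1
Why: Oxidative addition of monovalent cobalt into the strained C(=O)–C(=O) bond of the cyclobutenedione gives the five-membered maleoylcobalt metallacycle (trivalent cobalt), the known entry to such complexes, and exchange of both phosphines for chelating dimethylglyoxime and pyridine gives the air-stable octahedral form that is known to react with alkynes.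

Step 10
Reactants: 17 chloro(dimethylglyoxime)(pyridine)maleoylcobalt complex of 15; 18 acetylene
Product: 19 (S)-1-[5-(3,6-dioxocyclohexa-1,4-dien-1-yl)furan-3-yl]-4-methylpent-3-en-1-yl 3-methylbut-2-enoate (target)
Conditions: acetylene (1 atm), CoCl2·6H2O (1 equiv), ClCH2CH2Cl, 25 to 50 °C; work-up in air
Reagents that add atoms: none
Why: The Lewis acid CoCl2·6H2O opens a coordination site on the trivalent cobalt of 17, acetylene binds cis to an acyl carbon, migratory insertion into one Co–C(=O) bond gives a seven-membered cobaltacycle (Co–CH=CH–C(=O)–C(furyl)=CH–C(=O)), and C–C reductive elimination between the vinyl carbon and the second acyl carbon forms the second bond and releases the quinone and monovalent cobalt. The closest known reaction type is this very one, the benzoquinone synthesis from maleoylcobalt dimethylglyoxime complexes and alkynes (terminal alkynes included), used here with the parent alkyne. The six-membered quinone ring is closed as a formal [4+2] annulation of the four-carbon maleoyl unit with the two-carbon alkyne, the closing event being reductive elimination from the seven-membered metallacycle and not a polar cyclisation. No stereocentre is formed, and the existing (S) centre lies on the furan side chain, is never ionised under these near-neutral conditions and stays untouched. The step needs a single insertion and chemoselectivity for the alkyne over the prenyl, senecioate and furan π-bonds: the two acyl–cobalt bonds are held cis in the five-membered metallacycle so that one insertion is followed at once by ring-forming reductive elimination, alkenes do not insert into these acyl–cobalt bonds, and because acetylene is symmetric it does not matter which of the two unlike Co–acyl bonds reacts first.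

**Compound list**

1 | 5-bromofuran-3-carbaldehyde | O=Cc1coc(Br)c1 | starting material
2 | (−)-B-allyldiisopinocampheylborane, (−)-Ipc2B(allyl), both isopinocampheyl groups from (+)-α-pinene | C=CCB([C@@H]1C[C@@H]2C[C@H]([C@H]1C)C2(C)C)[C@@H]1C[C@@H]2C[C@H]([C@H]1C)C2(C)C | starting material
3 | (S)-1-(5-bromofuran-3-yl)but-3-en-1-ol | C=CC[C@H](O)c1coc(Br)c1 | intermediate
4 | 2-methylbut-2-ene | CC=C(C)C | starting material
5 | (S)-1-(5-bromofuran-3-yl)-4-methylpent-3-en-1-ol | CC(C)=CC[C@H](O)c1coc(Br)c1 | intermediate
6 | lithium (S)-1-(5-lithiofuran-3-yl)-4-methylpent-3-en-1-olate (dilithio alkoxide) | CC(C)=CC[C@H](O[Li])c1coc([Li])c1 | intermediate (not isolated)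
7 | (S)-4-methyl-1-[5-(tributylstannyl)furan-3-yl]pent-3-en-1-ol | CC(C)=CC[C@H](O)c1coc([Sn](CCCC)(CCCC)CCCC)c1 | intermediate
8 | 3-methylbut-2-enoic acid | CC(C)=CC(=O)O | starting material
9 | (S)-4-methyl-1-[5-(tributylstannyl)furan-3-yl]pent-3-en-1-yl 3-methylbut-2-enoate | CC(C)=CC[C@H](OC(=O)C=C(C)C)c1coc([Sn](CCCC)(CCCC)CCCC)c1 | intermediate
10 | diisopropyl squarate (3,4-diisopropoxycyclobut-3-ene-1,2-dione) | CC(C)OC1=C(OC(C)C)C(=O)C1=O | starting material
11 | 4-hydroxy-2,3-diisopropoxycyclobut-2-en-1-one (hydride adduct, racemic) | CC(C)OC1=C(OC(C)C)C(O)C1=O | intermediate (not isolated)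
12 | 3-isopropoxycyclobut-3-ene-1,2-dione | CC(C)OC1=CC(=O)C1=O | intermediate
13 | 3-hydroxycyclobut-3-ene-1,2-dione (semisquaric acid) | OC1=CC(=O)C1=O | intermediate
14 | 3-chlorocyclobut-3-ene-1,2-dione | ClC1=CC(=O)C1=O | intermediate
15 | (S)-1-[5-(3,4-dioxocyclobut-1-en-1-yl)furan-3-yl]-4-methylpent-3-en-1-yl 3-methylbut-2-enoate | CC(C)=CC[C@H](OC(=O)C=C(C)C)c1coc(C2=CC(=O)C2=O)c1 | intermediate
16 | 3-aryl-1-chloro-1,1-bis(triphenylphosphine)-1-cobaltacyclopent-3-ene-2,5-dione (trivalent cobalt; aryl = the 4-substituted furan-2-yl unit of 15; cobalt inserted between the two carbonyl carbons of 15) | CC(C)=CC[C@H](OC(=O)C=C(C)C)c1coc(C2=CC(=O)[Co-2](Cl)([P+](c3ccccc3)(c3ccccc3)c3ccccc3)([P+](c3ccccc3)(c3ccccc3)c3ccccc3)C2=O)c1 | intermediate (not isolated)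
17 | 3-aryl-1-chloro-1-(N,N'-bound dimethylglyoxime)-1-(pyridine)-1-cobaltacyclopent-3-ene-2,5-dione (trivalent cobalt; same aryl group; configuration at cobalt not specified) | CC(C)=CC[C@H](OC(=O)C=C(C)C)c1coc(C2=CC(=O)[Co-3]3(Cl)([n+]4ccccc4)([N+](O)=C(C)C(C)=[N+]3O)C2=O)c1 | intermediate
18 | acetylene | C#C | starting material
19 | (S)-1-[5-(3,6-dioxocyclohexa-1,4-dien-1-yl)furan-3-yl]-4-methylpent-3-en-1-yl 3-methylbut-2-enoate | CC(C)=CC[C@H](OC(=O)C=C(C)C)c1coc(C2=CC(=O)C=CC2=O)c1 | target

**Count and risks**

Total steps: 10. Longest linear sequence: 7 (steps 1, 2, 3, 4, 8, 9, 10, from 1); the side branch is steps 5 to 7.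

Steps most likely to fail:

Step 10 (annulation with acetylene). The risks are multiple insertion or oligomerisation of acetylene at cobalt, loss of CO from the metallacycle, and reduction of the new quinone by the monovalent cobalt that is released. The fallback replaces the metal-mediated ring expansion by a thermal one; it sets out from 15 and comes back at 19. Monolithium acetylide (from 18 and n-BuLi, THF, −78 °C) should add to the more electrophilic ring carbonyl of 15, the one next to the furyl-bearing carbon. This would give (S)-1-[5-(4-ethynyl-4-hydroxy-3-oxocyclobut-1-en-1-yl)furan-3-yl]-4-methylpent-3-en-1-yl 3-methylbut-2-enoate F1, as both epimers at the new carbinol carbon; addition at the other carbonyl would lead to the same quinone. Heating F1 in toluene at about 110 °C (Moore rearrangement: ring opening to the alkynyl vinylketene, closure onto the alkyne, hydrogen shift from O to C) should give 19.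

Step 8 (Stille coupling). The risks are decomposition of the very electrophilic chloride 14 (hydrolysis, nucleophilic attack at its unsubstituted ring CH) faster than oxidative addition, and protodestannylation of 9 by traces of HCl. The fallback uses organolithium addition to the squarate in place of cross-coupling; it sets out from 5 and comes back at 15.
- Silylation of 5 (TBSCl, imidazole, DMF) would give (S)-tert-butyl{[1-(5-bromofuran-3-yl)-4-methylpent-3-en-1-yl]oxy}dimethylsilane F2.
- Bromine–lithium exchange (n-BuLi, THF, −78 °C) and 1,2-addition to 10 would give the 4-furyl-4-hydroxy-2,3-diisopropoxycyclobut-2-en-1-one adduct F3.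
- Trifluoroacetic anhydride in the same flask should rearrange F3 to the 3-furyl-4-isopropoxycyclobut-3-ene-1,2-dione silyl ether F4.
- 1,2-Reduction with LiAlH(OtBu)3 at −78 °C would give the 2-furyl-4-hydroxy-3-isopropoxycyclobut-2-en-1-one hydride adduct F5.
- Dilute HCl should then give the 3-furylcyclobut-3-ene-1,2-dione silyl ether F6.
- HF·pyridine would remove the silyl group to give the hydroxy dione 3-{4-[(S)-1-hydroxy-4-methylpent-3-en-1-yl]furan-2-yl}cyclobut-3-ene-1,2-dione F7.
- Steglich esterification of F7 with 8 would give 15.

Step 9 (cobalt insertion and ligand exchange). The risks are that the monovalent cobalt is tied up by the furan and the two alkenes, that the acyl–cobalt intermediate loses CO before dimethylglyoxime traps it, or that the complex is lost on chromatography. The fallback couples the furan onto a ready-made quinone; it sets out from 9 and comes back at 19. Bromohydroquinone would be oxidised (Ag2O, Et2O) to 2-bromo-1,4-benzoquinone F8, and a Stille coupling of 9 with F8 (Pd(PPh3)4, CuBr, dioxane, 80 °C) should give 19 directly.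

Further compounds
F1 | step 10 | (S)-1-[5-(4-ethynyl-4-hydroxy-3-oxocyclobut-1-en-1-yl)furan-3-yl]-4-methylpent-3-en-1-yl 3-methylbut-2-enoate (both epimers at the ring carbinol) | CC(C)=CC[C@H](OC(=O)C=C(C)C)c1coc(C2=CC(=O)C2(O)C#C)c1
F2 | step 8 | (S)-tert-butyl{[1-(5-bromofuran-3-yl)-4-methylpent-3-en-1-yl]oxy}dimethylsilane | CC(C)=CC[C@H](O[Si](C)(C)C(C)(C)C)c1coc(Br)c1
F3 | step 8 | 4-{4-[(S)-1-(tert-butyldimethylsilyloxy)-4-methylpent-3-en-1-yl]furan-2-yl}-4-hydroxy-2,3-diisopropoxycyclobut-2-en-1-one | CC(C)=CC[C@H](O[Si](C)(C)C(C)(C)C)c1coc(C2(O)C(OC(C)C)=C(OC(C)C)C2=O)c1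
F4 | step 8 | 3-{4-[(S)-1-(tert-butyldimethylsilyloxy)-4-methylpent-3-en-1-yl]furan-2-yl}-4-isopropoxycyclobut-3-ene-1,2-dione | CC(C)=CC[C@H](O[Si](C)(C)C(C)(C)C)c1coc(C2=C(OC(C)C)C(=O)C2=O)c1
F5 | step 8 | 2-{4-[(S)-1-(tert-butyldimethylsilyloxy)-4-methylpent-3-en-1-yl]furan-2-yl}-4-hydroxy-3-isopropoxycyclobut-2-en-1-one | CC(C)=CC[C@H](O[Si](C)(C)C(C)(C)C)c1coc(C2=C(OC(C)C)C(O)C2=O)c1
F6 | step 8 | 3-{4-[(S)-1-(tert-butyldimethylsilyloxy)-4-methylpent-3-en-1-yl]furan-2-yl}cyclobut-3-ene-1,2-dione | CC(C)=CC[C@H](O[Si](C)(C)C(C)(C)C)c1coc(C2=CC(=O)C2=O)c1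
F7 | step 8 | 3-{4-[(S)-1-hydroxy-4-methylpent-3-en-1-yl]furan-2-yl}cyclobut-3-ene-1,2-dione | CC(C)=CC[C@H](O)c1coc(C2=CC(=O)C2=O)c1
F8 | step 9 | 2-bromo-1,4-benzoquinone | O=C1C=CC(=O)C(Br)=C1
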